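Ring carbons of the cyclohexane: C1 (CH–OAng beside the epoxide), C2 and C3 (epoxide, C3 with the methyl), C4 (CH–OH), C5 (CH–OAng), C6 (side chain). C1–C4 form an oxidised 2-methyl-1,3-diene whose inner carbons C2 and C3 are propyne. A ruthenium-catalysed tandem enyne cross-metathesis/ring-closing metathesis inserts propyne between the C1 vinyl and C4 propenyl groups of an acyclic syn-1,5-diene that already carries the O5 angelate and the C7 acrolein unit, forming C1=C2, C3=C4 and the ring at once. O5, O8 and O1 are then unveiled one at a time and acylated singly; singlet oxygen, Kornblum–DeLaMare cleavage, ketone reduction and directed epoxidation oxygenate the diene.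

Key step: step 4

Remarks on the chemistry:
- Further labels: C7 (carries the =CH2 carbon C14), C8 (side-chain CH–OAng), C9 (CH2), C10/C11 (side-chain epoxide), C15 (ring methyl). OAng = angelate, (Z)-2-methylbut-2-enoate. β is the ring face of the C1 oxygen; α is the face of O5 and C7 (and, in the target, of O4 and the ring epoxide oxygen).
- Assumption: the two reagent-controlled additions follow the usual facial models ((R)-TRIP: Re face of the aldehyde; B-allyldiisopinocampheylborane of the (+)-α-pinene series: Si face of the enal). If either sense proves reversed, the antipodal catalyst or reagent is taken.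
- Each esterification puts one angelate on the only hydroxyl that is free at that stage.

Step 1
Reactants: 1 3,3-diethoxyprop-1-yne; 2 vinylmagnesium bromide; 3 2-(iodomethyl)-4,4,5,5-tetramethyl-1,3,2-dioxaborolane
Product: 5 2-[(2E)-2-(diethoxymethyl)penta-2,4-dien-1-yl]-4,4,5,5-tetramethyl-1,3,2-dioxaborolane, via alkenylcopper 4 (not isolated)
Conditions: vinylmagnesium bromide (1.1 equiv), CuBr·SMe2 (1.1 equiv), Et2O/Me2S, −45 °C; then 1, −45 to −30 °C; then 3, HMPA, P(OEt)3, −45 to −20 °C
Reagents that add atoms: none
Why: Syn carbocupration of the acetylenic acetal places vinyl on the terminal carbon and copper on the carbon next to the acetal, cis to each other, and C-alkylation of this alkenylcopper by the iodomethylboronate below −20 °C (before β-elimination of ethoxide sets in) keeps that geometry, so the γ-vinyl group of the allylboronate lies cis to CH2B (carbocupration/alkylation).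

Step 2
Reactants: 5; 6 (E)-but-2-enal
Product: 8 (2E,4S,5S)-6-(diethoxymethyl)-5-ethenylhepta-2,6-dien-4-ol, via pinacol borate ester 7 (not isolated)
Conditions: (R)-3,3′-bis(2,4,6-triisopropylphenyl)-1,1′-binaphthyl-2,2′-diyl hydrogen phosphate ((R)-TRIP, 5 mol %), 4 Å molecular sieves, toluene, −30 °C; then triethanolamine, aq. NaHCO3, rt
Reagents that add atoms: none
Why: Chiral phosphoric acid-catalysed allylboration through a Zimmerman–Traxler chair: the γ-vinyl group cis to CH2B sits axial and gives the syn adduct, the catalyst directs attack to the Re face of the enal (C5 S, hence C6 S), the weak acid at low temperature over sieves leaves the diethyl acetal intact, and the mild basic work-up frees the alcohol from the borate.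

Step 3
Reactants: 8; 9 angelic acid
Product: 11 (2E,4S,5S)-5-ethenyl-6-formylhepta-2,6-dien-4-yl (2Z)-2-methylbut-2-enoate, via angelate acetal 10 (not isolated)
Conditions: angelic acid (1.5 equiv), 2,4,6-trichlorobenzoyl chloride, Et3N, toluene, rt; then 8, 60 °C (no DMAP); after aqueous work-up, oxalic acid (5% aq.), THF, rt
Reagents that add atoms: water, O
Why: Yamaguchi-type esterification through the mixed 2,4,6-trichlorobenzoic anhydride acylates the only hydroxyl (O5) without Z to E isomerisation of the angelate, and mild aqueous acid then hydrolyses the α,β-unsaturated diethyl acetal, so C8 is set free as an aldehyde that can no longer close onto O5; no stereocentre is touched.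

Step 4
Reactants: 11; 12 propyne
Product: 13 (1S,6S)-3-methyl-6-(3-oxoprop-1-en-2-yl)cyclohexa-2,4-dien-1-yl (2Z)-2-methylbut-2-enoate
Conditions: propyne (3 equiv, THF solution added over 6 h), second-generation Grubbs catalyst RuCl2(=CHPh)(PCy3)(H2IMes) (10 mol %), CH2Cl2 (20 mM), 40 °C, argon
Reagents that add atoms: none
Why: Tandem enyne cross-metathesis/ring-closing metathesis, the known route from 1,5-dienes and terminal alkynes to 2-substituted cyclohexa-1,3-dienes: the ruthenium alkylidene forms at the terminal C1 vinyl group, adds to propyne with C1 bonding to the unsubstituted alkyne carbon C2 (the usual 1,3-diene regiochemistry of enyne metathesis), and the resulting C3(CH3) vinylcarbene closes onto the C4 propenyl group. The six-membered ring is closed by this ring-closing metathesis (ruthenacyclobutane between the C3 carbene and C4=CH–CH3, propene lost). No stereocentre is created: C5 and C6 come from step 2 and are untouched, and the two new bonds are the ring double bonds C1=C2 and C3=C4. The step corrects its own geometry: only the vinylcarbene with a cis C1=C2 bond can close, the trans form isomerises or reverts within the reversible metathesis manifold, and propene loss drives both into 13. The selectivities needed are the site of initiation, the alkyne regiochemistry and inertness of the other alkenes: the first is secured because the C4 alkene is internal and deactivated by the allylic acyloxy group, the second is intrinsic to enyne metathesis, and the third because the C7 methylene is a 1,1-disubstituted acrolein-type alkene and the angelate a trisubstituted enoate, both poor metathesis partners. Slow addition of propyne suppresses alkyne oligomerisation.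

Step 5
Reactants: 13; 14 B-allyldiisopinocampheylborane of the (+)-α-pinene series
Product: 15 (1S,6S)-6-[(3S)-3-hydroxyhexa-1,5-dien-2-yl]-3-methylcyclohexa-2,4-dien-1-yl (2Z)-2-methylbut-2-enoate
Conditions: 14 (1.3 equiv), Et2O, −78 °C; then pH 7 phosphate buffer, MeOH, 30% H2O2, 0 °C
Reagents that add atoms: none
Why: Brown allylboration of the aldehyde through the chair transition state: the reagent adds to the Si face of the α-branched enal and sets C8 as S under reagent control, the dienyl angelate is not touched at −78 °C, and the buffered oxidative work-up spares the ester.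

Step 6
Reactants: 15; 9 angelic acid
Product: 16 (1S,6S)-3-methyl-6-[(3S)-3-{[(2Z)-2-methylbut-2-enoyl]oxy}hexa-1,5-dien-2-yl]cyclohexa-2,4-dien-1-yl (2Z)-2-methylbut-2-enoate
Conditions: angelic acid (2 equiv), 2,4,6-trichlorobenzoyl chloride, Et3N, toluene, rt; then 15, 50 °C (no DMAP)
Reagents that add atoms: none
Why: Mixed-anhydride (Yamaguchi-type) esterification of the only free hydroxyl (O8) without Z to E isomerisation of the angelate; no stereocentre is touched.

Step 7
Reactants: 16
Product: 17 endoperoxide of 16: O–O bridge from C1 to C4 on the β face (2,3-dioxabicyclo[2.2.2]oct-5-ene), 5α-OAng, 6α side chain CH2=C–CH(OAng)–CH2CH=CH2 (8S)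
Conditions: O2, visible light, 5,10,15,20-tetraphenylporphyrin (cat.), CH2Cl2, −20 °C
Reagents that add atoms: dioxygen (as singlet oxygen), O=O
Why: [4+2] cycloaddition of singlet oxygen to the cyclohexa-1,3-diene occurs on the β face, opposite to the cis C5 angelate and C6 side chain, and fixes O1 and O4 β; the mono- and 1,1-disubstituted alkenes and the electron-poor angelates react far more slowly.

Step 8
Reactants: 17
Product: 18 hydroxy enone bis-angelate: C4 ketone, C2=C3, 1β-OH, 5α-OAng, 6α side chain CH2=C–CH(OAng)–CH2CH=CH2 (8S)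
Conditions: Et3N (0.5 equiv), CH2Cl2, 0 °C
Reagents that add atoms: none
Why: Kornblum–DeLaMare rearrangement: the amine removes the C4–H, the bridgehead proton acidified by the adjacent C5 acyloxy group, the O–O bond breaks, and the C4 ketone and the C1 β-hydroxyl (configuration from step 7) result.

Step 9
Reactants: 18; 9 angelic acid
Product: 19 tris-angelate enone with allyl terminus (O1, O5, O8 acylated; C4 ketone)
Conditions: angelic acid (2 equiv), 2,4,6-trichlorobenzoyl chloride, Et3N, toluene, rt; then 18, 60 °C (no DMAP)
Reagents that add atoms: none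
Why: Mixed-anhydride (Yamaguchi-type) esterification of the only free hydroxyl (O1) without Z to E isomerisation; no stereocentre is touched and the C4 ketone holds the place of the hydroxyl that stays free.

Step 10
Reactants: 19; 20 2-methylbut-2-ene
Product: 21 prenyl tris-angelate (C9H2–C10H=C11(CH3)2 side chain, C4 ketone)
Conditions: 2-methylbut-2-ene (excess), second-generation Grubbs catalyst RuCl2(=CHPh)(PCy3)(H2IMes) (5 mol %), CH2Cl2, 40 °C
Reagents that add atoms: none
Why: Olefin cross-metathesis of the terminal allyl group with 2-methylbut-2-ene installs the prenyl terminus; the enone, the angelates and the 1,1-disubstituted C7 methylene are unreactive.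

Step 11
Reactants: 21
Product: 22 (10R)-10,11-epoxide of 21
Conditions: 1,2:4,5-di-O-isopropylidene-β-D-erythro-2,3-hexodiulo-2,6-pyranose (Shi ketone from D-fructose, 30 mol %), Oxone (2KHSO5·KHSO4·K2SO4), K2CO3, Bu4NHSO4, MeCN/dimethoxymethane/aq. Na2B4O7 buffer (pH 10.5), 0 °C
Reagents that add atoms: potassium peroxymonosulfate, [K+].[O-]S(=O)(=O)OO
Why: Shi epoxidation: the fructose-derived dioxirane attacks the electron-rich trisubstituted C10=C11 alkene through the spiro transition state to give the 10R epoxide under catalyst control, and leaves the electron-poor enone and angelate alkenes and the deactivated 1,1-disubstituted alkene.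

Step 12
Reactants: 22
Product: 23 allylic alcohol: 4α-OH, C2=C3, otherwise as 22
Conditions: NaBH4, CeCl3·7H2O, MeOH, −78 °C; AcOH quench at −78 °C
Reagents that add atoms: none
Why: Luche 1,2-reduction: hydride adds to the β face of the C4 carbonyl, anti to the axial α-acyloxy group at C5 (Felkin–Anh, axial attack), so the new hydroxyl is α and cis to O5; esters and epoxide survive at −78 °C.

Step 13
Reactants: 23
Product: 24 target CNP0147918.1
Conditions: vanadyl acetylacetonate VO(C5H7O2)2 (5 mol %), t-BuOOH, CH2Cl2, 0 °C to rt
Reagents that add atoms: tert-butyl hydroperoxide, CC(C)(C)OO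
Why: Vanadium-catalysed hydroxyl-directed epoxidation delivers oxygen to C2=C3 from the face of the allylic C4 hydroxyl (α), cis to O4 and trans to the C1 angelate, and does not touch the non-allylic alkenes.

Compound list
1 | 3,3-diethoxyprop-1-yne (propiolaldehyde diethyl acetal) | C#CC(OCC)OCC | starting material
2 | vinylmagnesium bromide | C=C[Mg]Br | starting material
3 | 2-(iodomethyl)-4,4,5,5-tetramethyl-1,3,2-dioxaborolane | ICB1OC(C)(C)C(C)(C)O1 | starting material
4 | [(1Z)-1-(diethoxymethyl)buta-1,3-dien-1-yl]copper (copper cis to vinyl) | C=C/C=C(\[Cu])C(OCC)OCC | intermediate (not isolated)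
5 | 2-[(2E)-2-(diethoxymethyl)penta-2,4-dien-1-yl]-4,4,5,5-tetramethyl-1,3,2-dioxaborolane | C=C/C=C(\CB1OC(C)(C)C(C)(C)O1)C(OCC)OCC | intermediate
6 | (E)-but-2-enal | C/C=C/C=O | starting material
7 | 2-{[(2E,4S,5S)-6-(diethoxymethyl)-5-ethenylhepta-2,6-dien-4-yl]oxy}-4,4,5,5-tetramethyl-1,3,2-dioxaborolane | C=C([C@H](C=C)[C@H](/C=C/C)OB1OC(C)(C)C(C)(C)O1)C(OCC)OCC | intermediate (not isolated)
8 | (2E,4S,5S)-6-(diethoxymethyl)-5-ethenylhepta-2,6-dien-4-ol | C=C([C@H](C=C)[C@H](/C=C/C)O)C(OCC)OCC | intermediate
9 | angelic acid, (Z)-2-methylbut-2-enoic acid | C/C=C(/C)C(=O)O | starting material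
10 | (2E,4S,5S)-6-(diethoxymethyl)-5-ethenylhepta-2,6-dien-4-yl (2Z)-2-methylbut-2-enoate | C=C([C@H](C=C)[C@H](/C=C/C)OC(=O)/C(C)=C\C)C(OCC)OCC | intermediate (not isolated)
11 | (2E,4S,5S)-5-ethenyl-6-formylhepta-2,6-dien-4-yl (2Z)-2-methylbut-2-enoate | C=C([C@H](C=C)[C@H](/C=C/C)OC(=O)/C(C)=C\C)C=O | intermediate
12 | propyne | CC#C | starting material
13 | (1S,6S)-3-methyl-6-(3-oxoprop-1-en-2-yl)cyclohexa-2,4-dien-1-yl (2Z)-2-methylbut-2-enoate (O5 and C7 cis) | C=C([C@H]1[C@@H](OC(=O)/C(C)=C\C)C=C(C)C=C1)C=O | intermediate
14 | B-allyldiisopinocampheylborane, (+)-α-pinene series | C=CCB([C@@H]1C[C@@H]2C[C@H]([C@H]1C)C2(C)C)[C@@H]1C[C@@H]2C[C@H]([C@H]1C)C2(C)C | starting material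
15 | (1S,6S)-6-[(3S)-3-hydroxyhexa-1,5-dien-2-yl]-3-methylcyclohexa-2,4-dien-1-yl (2Z)-2-methylbut-2-enoate | C=C([C@H]1[C@@H](OC(=O)/C(C)=C\C)C=C(C)C=C1)[C@H](CC=C)O | intermediate
16 | (1S,6S)-3-methyl-6-[(3S)-3-{[(2Z)-2-methylbut-2-enoyl]oxy}hexa-1,5-dien-2-yl]cyclohexa-2,4-dien-1-yl (2Z)-2-methylbut-2-enoate | C=C([C@H]1[C@@H](OC(=O)/C(C)=C\C)C=C(C)C=C1)[C@H](CC=C)OC(=O)/C(C)=C\C | intermediate
17 | bis-angelate endoperoxide: β-face O–O bridge C1 to C4, 5α-OAng, 6α side chain, 8S | C=C([C@H]1[C@@H](OC(=O)/C(C)=C\C)[C@@H]2OO[C@H]1C=C2C)[C@H](CC=C)OC(=O)/C(C)=C\C | intermediate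
18 | hydroxy enone bis-angelate: C4 ketone, 1β-OH, 5α-OAng, 8S-OAng | C=C([C@H]1[C@@H](OC(=O)/C(C)=C\C)C(=O)C(C)=C[C@@H]1O)[C@H](CC=C)OC(=O)/C(C)=C\C | intermediate
19 | tris-angelate enone with allyl terminus | C=C([C@H]1[C@@H](OC(=O)/C(C)=C\C)C(=O)C(C)=C[C@@H]1OC(=O)/C(C)=C\C)[C@H](CC=C)OC(=O)/C(C)=C\C | intermediate
20 | 2-methylbut-2-ene | CC=C(C)C | starting material
21 | tris-angelate enone with prenyl terminus | C=C([C@H]1[C@@H](OC(=O)/C(C)=C\C)C(=O)C(C)=C[C@@H]1OC(=O)/C(C)=C\C)[C@H](CC=C(C)C)OC(=O)/C(C)=C\C | intermediate
22 | tris-angelate enone with (10R)-10,11-epoxide | C=C([C@H]1[C@@H](OC(=O)/C(C)=C\C)C(=O)C(C)=C[C@@H]1OC(=O)/C(C)=C\C)[C@H](C[C@H]1OC1(C)C)OC(=O)/C(C)=C\C | intermediate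
23 | 4α-allylic alcohol (C2=C3) with side-chain epoxide | C=C([C@H]1[C@@H](OC(=O)/C(C)=C\C)[C@@H](O)C(C)=C[C@@H]1OC(=O)/C(C)=C\C)[C@H](C[C@H]1OC1(C)C)OC(=O)/C(C)=C\C | intermediate
24 | CNP0147918.1 | C=C([C@H]1[C@@H](OC(=O)/C(C)=C\C)[C@@H](O)[C@@]2(C)O[C@H]2[C@@H]1OC(=O)/C(C)=C\C)[C@H](C[C@H]1OC1(C)C)OC(=O)/C(C)=C\C | target

Total step count: 13. Longest linear sequence: 13 steps (from 3,3-diethoxyprop-1-yne).

Steps most likely to fail

Step 4. Propyne may oligomerise on the ruthenium carbene, and the trans-configured vinylcarbene may be intercepted by another alkene before it isomerises, so that acyclic trienes accumulate. Loss of angelic acid from the product diene with aromatisation is a further drain. The fallback sets out from 11 and uses alkene metathesis only. Cross-metathesis of the C1 vinyl group with isoprene (second-generation Hoveyda–Grubbs catalyst RuCl2(=CH–C6H4–2-OiPr)(H2IMes), CH2Cl2, 40 °C) gives the triene (2E,4S,5S)-6-formyl-5-(3-methylbuta-1,3-dien-1-yl)hepta-2,6-dien-4-yl angelate F1. Ring-closing metathesis between its terminal C3=CH2 and the C4 propenyl group (same catalyst, toluene, 60 °C, argon purge) then closes the ring and comes back at 13. The disubstituted C1=C2 bond equilibrates by secondary metathesis, which feeds the cis isomer that cyclises.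

Step 1. β-Elimination of ethoxide from the α-cuprio acetal to an ethoxyallene may outrun the slow alkylation by the iodomethylboronate, and transfer of the vinyl group to the alkyne may be incomplete. The fallback sets out from 1 and 2 and separates the two events. The alkenylcopper formed as in step 1 is quenched at −45 °C with iodine, which is fast enough to beat the elimination, and gives (3Z)-5,5-diethoxy-4-iodopenta-1,3-diene F2. Separately, 3 is converted with zinc dust (THF, rt) into the boromethylzinc iodide. Negishi coupling of F2 with this zinc reagent (Pd(PPh3)4, zerovalent palladium, 5 mol %, THF, rt) proceeds with retention of the alkene geometry and comes back at 5.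

Step 8. The base may abstract the C1–H instead of the C4–H and give the regioisomeric hydroxy enone, and base-induced loss of the α-acyloxy group may follow. The fallback sets out from 16 and avoids the endoperoxide. Epoxidation of the more electron-rich trisubstituted C3=C4 bond of the diene (m-chloroperbenzoic acid, NaHCO3, CH2Cl2, −20 °C) on the face opposite to the C5 angelate gives the 3β,4β-vinyl epoxide F3. Palladium-catalysed 1,4-opening with angelic acid 9 (Pd(PPh3)4, zerovalent palladium, 5 mol %, THF, 0 °C) proceeds through the π-allyl complex with overall retention and gives the cis-1β-angeloyloxy-4β-alcohol F4. Oxidation of its only free hydroxyl (Dess–Martin periodinane, NaHCO3, CH2Cl2, 0 °C) comes back at 19.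

Further compounds
F1 | step 4 | (2E,4S,5S)-6-formyl-5-(3-methylbuta-1,3-dien-1-yl)hepta-2,6-dien-4-yl (2Z)-2-methylbut-2-enoate (E/Z mixture at C1=C2) | C=C([C@H](C=CC(C)=C)[C@H](/C=C/C)OC(=O)/C(C)=C\C)C=O
F2 | step 1 | (3Z)-5,5-diethoxy-4-iodopenta-1,3-diene | C=C/C=C(\I)C(OCC)OCC
F3 | step 8 | 3β,4β-epoxide of 16 (vinyl epoxide, C1=C2 retained) | C=C([C@H]1[C@@H](OC(=O)/C(C)=C\C)[C@@H]2O[C@]2(C)C=C1)[C@H](CC=C)OC(=O)/C(C)=C\C
F4 | step 8 | tris-angelate 4β-alcohol (1β-OAng, C2=C3, 5α-OAng, 8S-OAng) | C=C([C@H]1[C@@H](OC(=O)/C(C)=C\C)[C@H](O)C(C)=C[C@@H]1OC(=O)/C(C)=C\C)[C@H](CC=C)OC(=O)/C(C)=C\C
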